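At the end of the dusk run, 8.80% of the charge reads as neither substrate nor target. I call this the hold-up, the share fed so far minus substrate minus target.

all flasks: gas 46 mM (held)

|  | substrate | temperature | remark | time |
|---|---|---|---|---|
| dusk | 0.97 M (fed, over 3.0 h) | 8 °C | run made earlier; the fed solution adds 0.25 times the starting volume |  |
| dawn | 1.5 M (fed, over 3.0 h) | 24 °C | run made earlier; the fed solution adds 0.25 times the starting volume |  |
| east | 0.69 M (fed, over 3.0 h) |  | at 0 °C until 3.0 h, from then on at 30 °C; the fed solution adds 0.25 times the starting volume | 5.0 h |
| west | 0.69 M (fed, over 2.0 h) |  | at 0 °C throughout; the fed solution adds 0.25 times the starting volume | 5.0 h |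

dusk run (percent of the substrate charged)

| time / h | target / % | substrate / % |
|---|---|---|
| 1.00 | 7.6 | 19.9 |
| 2.00 | 24.7 | 30.7 |
| 3.00 | 48.5 | 35.5 |
| 4.00 | 69.7 | 18.7 |
| 5.00 | 81.2 | 10.0 |

dawn run (percent of the substrate charged)

| time / min | target / % | substrate / % |
|---|---|---|
| 8.00 | 0.6 | 3.7 |
| 15.0 | 1.7 | 7.3 |
| 25.0 | 1.6 | 10.5 |
| 50.0 | 6.2 | 18.0 |
| 90.0 | 20.0 | 26.9 |

(each reading ± 0.5 percentage points)

- amounts are per litre of the starting volume; all of the dose is in the solution fed
- at the start none of the gas is in solution
- a reading or a percentage of target counts all its forms, free or not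
- percentages count the whole charge, also what has not yet gone in

East and west get the same charge and stop at the same hour. But east is fed more slowly and is warmed after its feed, while west stays at 0 °C.

In the dusk run the hold-up reads 16.0% at the end of the feed, so it shrinks once the feed stops. In the dawn run, at 24 °C, it reads 3.10% with half of the feed given. So the dawn run, warmer but with a larger charge, reads less than dusk's 5.83% with a third given.

- the winner by amount of target, in percent of the substrate charged; "neither" if no more than 2 percentage points parts them (east / west / neither)
- how much target is there at the end, in percent of the substrate charged: east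
- how much target is there at the end, in percent of the substrate charged: west

Target is the charge less substrate less hold-up. I assume both flasks end with dusk's 10.0% substrate. East ends warmer than dawn, so as a rough guess I give it dawn's mid-feed hold-up, which makes 86.9%. West is colder than dusk, so as a rough guess I give it the end hold-up of dusk, the colder run, which makes 81.2%. So my estimate puts east ahead of west.

The forecast also names east, with 88% for east and 69% for west, which is lower than mine for west, and its ground for east is “warming after the feed quickly clears the accumulated intermediate”.

East ends with 85.7% and west with 78.0%, so east wins.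

    reagent + intermediate → side product (k = 1.50 L mol⁻¹ h⁻¹, Ea = 70.0 kJ mol⁻¹)
    reagent + intermediate → target (k = 25.0 L mol⁻¹ h⁻¹, Ea = 60.0 kJ mol⁻¹)
    crystals ⇌ target, rate k3*(cs3 - [target]) while solid is left; crystals form when [target] > cs3 (solubility = 24.0 mM, k = 46.0 h⁻¹)
    gas ⇌ reagent, rate k4*(csat - [reagent]) (kL = 120 h⁻¹)
    substrate + reagent ⇌ intermediate (K = 21.0 L mol⁻¹, k = 40.0 L mol⁻¹ h⁻¹, Ea = 47.0 kJ mol⁻¹, ΔH = −59.0 kJ mol⁻¹)
    (constants at 0 °C)

The hold-up ends at 7.17% in east and 11.8% in west, and it counts side product as well as intermediate. At 2.74 h in east, intermediate falls back 1.6 times faster than it goes on. Of what goes on at that time in east, target takes 17 times the rate of side product. The neighbour, east with 2.8 M substrate, ends with 80.6% target, 12.2% substrate and a hold-up of 7.20%.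

The numbers in the tables are calculated for an exercise, noise included.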